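The route rests on cutting the C1'–C2' bond between the OCH2 carbon and the vinylic CH of the (E)-C2'=C3' alkene. The key step exploits the fact that O4 of the 2H-chromen-2-one ring is a vinylogous carboxylate oxygen. C1' can therefore carry zinc, as in acyloxymethylzinc reagents, and it has no β-hydrogen. A Pd-catalysed Negishi coupling joins this zinc reagent to an (E)-alkenyl iodide that already holds the C4' silyl ether and the C6' peroxide (masked as a peroxyketal). The coupling transfers the alkene geometry and completes the skeleton under neutral conditions. One mild acid step then frees OH and OOH. C4' comes from a boron aldol, C6' from CBS reduction and SN2 inversion.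

Key step: step 11

Remark: the side chain is numbered C1' (OCH2) to C8' (terminal =CH2). The target is (2'E,4'S,6'S), so OH and OOH are 1,3-anti, and the alcohol that is displaced with inversion must be the 1,3-syn (4'S,6'R) isomer.

Step 1
Reactants: 1 1-(2-hydroxy-6-methylphenyl)ethan-1-one
Product: 2 4-hydroxy-5-methyl-2H-chromen-2-one
Conditions: NaH, (EtO)2CO, toluene, 110 °C; then aq. HCl
Reagents that add atoms: diethyl carbonate, CCOC(=O)OCC
Why: Claisen-type C-acylation of the ketone enolate by the carbonate followed by lactonisation onto the phenoxide (the standard 4-hydroxycoumarin synthesis) builds the pyranone ring and places the aryl methyl group at C5.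

Step 2
Reactants: 2 4-hydroxy-5-methyl-2H-chromen-2-one
Product: 3 4-(chloromethoxy)-5-methyl-2H-chromen-2-one
Conditions: ClCH2OSO2Cl, NaHCO3, Bu4NHSO4 (cat.), CH2Cl2/H2O, 0 °C to rt
Reagents that add atoms: chloromethyl chlorosulfate, ClCOS(=O)(=O)Cl
Why: Phase-transfer O-chloromethylation, the method used to make chloromethyl esters, applies because 2 is a vinylogous carboxylic acid, and the hard electrophile with the ion pair in CH2Cl2 should favour O4 over C3.

Step 3
Reactants: 3 4-(chloromethoxy)-5-methyl-2H-chromen-2-one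
Product: 4 4-(iodomethoxy)-5-methyl-2H-chromen-2-one
Conditions: NaI, acetone, rt, dark
Reagents that add atoms: sodium iodide, [Na+].[I-]
Why: Finkelstein halide exchange, driven by precipitation of NaCl, gives the iodide needed for mild zinc insertion, as in the conversion of chloromethyl esters into iodomethyl esters.

Step 4
Reactants: 5 2,3-dimethylbut-2-ene
Product: 6 2-hydroperoxy-2-methoxypropane
Conditions: O3, MeOH/CH2Cl2, −78 °C; N2 purge
Reagents that add atoms: ozone, [O-][O+]=O; methanol, CO
Why: Ozonolysis in a participating solvent traps the Criegee carbonyl oxide from the symmetrical alkene with methanol and gives the acid-labile, ketal-protected form of hydrogen peroxide.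

Step 5
Reactants: 7 prop-2-yn-1-ol
Product: 9 (E)-3-iodo-2-methylprop-2-en-1-ol, via alkenylalane 8 (not isolated)
Conditions: Me3Al, Cp2ZrCl2 (cat.), CH2Cl2, 0 °C to rt; then I2, THF, −30 °C; aqueous work-up
Reagents that add atoms: trimethylaluminium, C[Al](C)C; iodine, II
Why: Negishi zirconium-catalysed carboalumination adds Me and Al syn, with Al at the terminal carbon, and iodinolysis with retention fixes the E geometry that later becomes C2'=C3'.

Step 6
Reactants: 9 (E)-3-iodo-2-methylprop-2-en-1-ol
Product: 10 (E)-3-iodo-2-methylprop-2-enal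
Conditions: MnO2, CH2Cl2, rt
Reagents that add atoms: none
Why: MnO2 oxidation of an allylic alcohol stops at the enal and leaves the alkenyl iodide and its geometry untouched.

Step 7
Reactants: 11 3-methylbut-3-en-2-one; 10 (E)-3-iodo-2-methylprop-2-enal
Product: 14 (5S,6E)-5-hydroxy-7-iodo-2,6-dimethylhepta-1,6-dien-3-one, via enol borinate 12 (not isolated), via boron aldolate 13 (not isolated)
Conditions: (+)-Ipc2BCl, Et3N, Et2O, 0 °C; then 10, −78 to −20 °C; then H2O2, MeOH, pH 7 buffer, 0 °C
Reagents that add atoms: none
Why: In this diisopinocampheylboron-mediated asymmetric aldol reaction of a methyl ketone, kinetic enolisation at the methyl group gives 12, whose (+)-Ipc ligands should direct addition to the si face of enal 10 through a cyclic transition state and set C4' as S; the moderate face bias typical of unsubstituted enol borinates is upgraded in step 9.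

Step 8
Reactants: 14 (5S,6E)-5-hydroxy-7-iodo-2,6-dimethylhepta-1,6-dien-3-one
Product: 15 (5S,6E)-7-iodo-2,6-dimethyl-5-(triethylsilyloxy)hepta-1,6-dien-3-one
Conditions: TESCl, imidazole, CH2Cl2, 0 °C
Reagents that add atoms: chlorotriethylsilane, CC[Si](Cl)(CC)CC
Why: Imidazole-promoted silylation is mild enough to avoid retro-aldol or β-elimination, and it installs a group that falls off under the same acid conditions as the peroxyketal.

Step 9
Reactants: 15 (5S,6E)-7-iodo-2,6-dimethyl-5-(triethylsilyloxy)hepta-1,6-dien-3-one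
Product: 16 (3R,5S,6E)-7-iodo-2,6-dimethyl-5-(triethylsilyloxy)hepta-1,6-dien-3-ol
Conditions: (S)-Me-CBS (cat.), catecholborane, toluene, −78 °C
Reagents that add atoms: none
Why: In the Corey–Bakshi–Shibata reduction the isopropenyl group acts as the large substituent, so the (S)-catalyst should give the (3R)-alcohol (C6') by 1,2-reduction while catecholborane at −78 °C spares the alkenes; because this second reagent-controlled step sends most of the minor enantiomer of 15 into the separable 3,5-anti diastereomer, chromatography should raise the enantiopurity of syn-16 (Horeau-type amplification).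

Step 10
Reactants: 16 (3R,5S,6E)-7-iodo-2,6-dimethyl-5-(triethylsilyloxy)hepta-1,6-dien-3-ol; 6 2-hydroperoxy-2-methoxypropane
Product: 18 triethyl{[(1E,3S,5S)-1-iodo-5-[(2-methoxypropan-2-yl)peroxy]-2,6-dimethylhepta-1,6-dien-3-yl]oxy}silane, via allylic mesylate 17 (not isolated)
Conditions: MsCl, Et3N, THF, −30 °C; then 6, KOtBu, 18-crown-6, DMF, −30 to 0 °C
Reagents that add atoms: none
Why: Mesylation followed by SN2 alkylation of the peroxyketal-protected hydroperoxide anion, an α-effect nucleophile, should invert C6' from R to S, and the cold one-pot protocol avoids handling the labile allylic mesylate and favours direct attack over SN2' attack and E2 loss.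

Step 11
Reactants: 4 4-(iodomethoxy)-5-methyl-2H-chromen-2-one; 18 triethyl{[(1E,3S,5S)-1-iodo-5-[(2-methoxypropan-2-yl)peroxy]-2,6-dimethylhepta-1,6-dien-3-yl]oxy}silane
Product: 20 4-{[(2E,4S,6S)-6-[(2-methoxypropan-2-yl)peroxy]-3,7-dimethyl-4-(triethylsilyloxy)octa-2,7-dien-1-yl]oxy}-5-methyl-2H-chromen-2-one, via organozinc iodide 19 (not isolated)
Conditions: 4, Zn dust, LiCl, THF, rt, solution filtered from excess Zn; then 18, Pd(dba)2 (cat.), P(2-furyl)3 (cat.), THF, 0 °C to rt
Reagents that add atoms: none
Why: Zinc inserts into the activated C–I bond of 4 to give 19, stabilised like the known (acyloxymethyl)zinc iodides because O4 of the chromen-2-one ring is a vinylogous carboxylate oxygen; Pd(0) then adds oxidatively to the C(sp2)–I bond of 18 with retention, 19 transfers its CH2 group to palladium, and reductive elimination forms the C2'–C1' bond (Negishi coupling). The closest known reaction type is the Pd(dba)2/tri(2-furyl)phosphine-catalysed coupling of functionalised alkylzinc iodides with alkenyl iodides at room temperature, and Pd(0)-catalysed couplings of peroxide-bearing alkenyl iodides are also known. No ring is closed and no stereocentre is made: the E geometry set in step 5 is carried over stereospecifically, and C4' and C6' are spectators. The transferred carbon has no β-hydrogen, so β-hydride elimination, the usual weakness of sp3 partners, cannot occur. Palladium must choose the C–I bond over the O–O bond, the allylic C6'–OO bond and the allylic C1'–O4 bond of product 20; the fast oxidative addition of an alkenyl iodide at or below rt, the weakly donating phosphine, the poor leaving-group quality of a peroxyketal anion and the hindered trisubstituted allyl unit of 20 should secure this. The organozinc halide is too weak a nucleophile to attack the lactone, the silyl ether or the dialkyl-type peroxide.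

Step 12
Reactants: 20 4-{[(2E,4S,6S)-6-[(2-methoxypropan-2-yl)peroxy]-3,7-dimethyl-4-(triethylsilyloxy)octa-2,7-dien-1-yl]oxy}-5-methyl-2H-chromen-2-one
Product: 21 4-{[(2E,4S,6S)-6-hydroperoxy-4-hydroxy-3,7-dimethylocta-2,7-dien-1-yl]oxy}-5-methyl-2H-chromen-2-one
Conditions: AcOH/THF/H2O, 0 °C to rt
Reagents that add atoms: none
Why: Mild acid hydrolysis cleaves the peroxyketal and the triethylsilyl ether in one operation without breaking a C–O bond at C4' or C6', and it is too weak to trigger Hock cleavage of the hydroperoxide or ionisation of the allylic coumarinyl ether.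

Compound list
1 | 1-(2-hydroxy-6-methylphenyl)ethan-1-one | CC(=O)c1c(C)cccc1O | starting material
2 | 4-hydroxy-5-methyl-2H-chromen-2-one | Oc1cc(=O)oc2cccc(C)c12 | intermediate
3 | 4-(chloromethoxy)-5-methyl-2H-chromen-2-one | ClCOc1cc(=O)oc2cccc(C)c12 | intermediate
4 | 4-(iodomethoxy)-5-methyl-2H-chromen-2-one | ICOc1cc(=O)oc2cccc(C)c12 | intermediate
5 | 2,3-dimethylbut-2-ene | CC(C)=C(C)C | starting material
6 | 2-hydroperoxy-2-methoxypropane | COC(C)(C)OO | intermediate
7 | prop-2-yn-1-ol | C#CCO | starting material
8 | (E)-3-(dimethylalumanyloxy)-2-methylprop-1-enyl(dimethyl)alumane | C[Al](C)OC/C(C)=C/[Al](C)C | intermediate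
9 | (E)-3-iodo-2-methylprop-2-en-1-ol | OC/C(C)=C/I | intermediate
10 | (E)-3-iodo-2-methylprop-2-enal | O=C/C(C)=C/I | intermediate
11 | 3-methylbut-3-en-2-one | CC(=O)C(C)=C | starting material
12 | (3-methylbuta-1,3-dien-2-yl) diisopinocampheylborinate, Ipc groups of the (+)-Ipc2BCl series | C=C(C)C(=C)OB([C@H]1C[C@H]2C[C@@H]([C@@H]1C)C2(C)C)[C@H]1C[C@H]2C[C@@H]([C@@H]1C)C2(C)C | intermediate
13 | diisopinocampheylboron aldolate of 14 | C=C(C)C(=O)C[C@H](OB([C@H]1C[C@H]2C[C@@H]([C@@H]1C)C2(C)C)[C@H]1C[C@H]2C[C@@H]([C@@H]1C)C2(C)C)/C(C)=C/I | intermediate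
14 | (5S,6E)-5-hydroxy-7-iodo-2,6-dimethylhepta-1,6-dien-3-one | C=C(C)C(=O)C[C@H](O)/C(C)=C/I | intermediate
15 | (5S,6E)-7-iodo-2,6-dimethyl-5-(triethylsilyloxy)hepta-1,6-dien-3-one | C=C(C)C(=O)C[C@H](O[Si](CC)(CC)CC)/C(C)=C/I | intermediate
16 | (3R,5S,6E)-7-iodo-2,6-dimethyl-5-(triethylsilyloxy)hepta-1,6-dien-3-ol | C=C(C)[C@@H](C[C@H](O[Si](CC)(CC)CC)/C(C)=C/I)O | intermediate
17 | (3R,5S,6E)-7-iodo-2,6-dimethyl-5-(triethylsilyloxy)hepta-1,6-dien-3-yl methanesulfonate | C=C(C)[C@@H](C[C@H](O[Si](CC)(CC)CC)/C(C)=C/I)OS(C)(=O)=O | intermediate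
18 | triethyl{[(1E,3S,5S)-1-iodo-5-[(2-methoxypropan-2-yl)peroxy]-2,6-dimethylhepta-1,6-dien-3-yl]oxy}silane | C=C(C)[C@H](C[C@H](O[Si](CC)(CC)CC)/C(C)=C/I)OOC(C)(C)OC | intermediate
19 | {[(5-methyl-2-oxo-2H-chromen-4-yl)oxy]methyl}zinc iodide | I[Zn]COc1cc(=O)oc2cccc(C)c12 | intermediate
20 | 4-{[(2E,4S,6S)-6-[(2-methoxypropan-2-yl)peroxy]-3,7-dimethyl-4-(triethylsilyloxy)octa-2,7-dien-1-yl]oxy}-5-methyl-2H-chromen-2-one | C=C(C)[C@H](C[C@H](O[Si](CC)(CC)CC)/C(C)=C/COc1cc(=O)oc2cccc(C)c12)OOC(C)(C)OC | intermediate
21 | 4-{[(2E,4S,6S)-6-hydroperoxy-4-hydroxy-3,7-dimethylocta-2,7-dien-1-yl]oxy}-5-methyl-2H-chromen-2-one | C=C(C)[C@H](C[C@H](O)/C(C)=C/COc1cc(=O)oc2cccc(C)c12)OO | target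

Total step count: 12. Longest linear sequence: 8 steps (7 to 21, steps 5–12).

Steps most likely to fail

1. Step 11.
- What may go wrong: reductive cleavage of the O–O bond by low-valent palladium or residual zinc, carbenoid-type decay of the zinc reagent before transmetalation, or palladium-induced ionisation of the new allylic C1'–O4 bond with allyl transfer to C3 of the coumarin.
- Fallback: the same bond is formed by a radical route before any peroxide is present. It sets out from 2 and 16 and comes back at 20.
- Compound 2 is alkylated with tert-butyl bromoacetate (K2CO3, acetone) to tert-butyl [(5-methyl-2-oxo-2H-chromen-4-yl)oxy]acetate F1. TFA in CH2Cl2 then gives [(5-methyl-2-oxo-2H-chromen-4-yl)oxy]acetic acid F2.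
- Iridium/nickel metallaphotoredox decarboxylative alkenylation of F2 with alkenyl iodide 16 (Ir[dF(CF3)ppy]2(dtbbpy)PF6, NiCl2·glyme, dtbbpy, Cs2CO3, DMF, blue light, rt) should give 4-{[(2E,4S,6R)-6-hydroxy-3,7-dimethyl-4-(triethylsilyloxy)octa-2,7-dien-1-yl]oxy}-5-methyl-2H-chromen-2-one F3.
- Mesylation gives the corresponding 6-methanesulfonate F4, and displacement with the potassium salt of 6 gives 20.

2. Step 10.
- What may go wrong: attack of the peroxy anion at the terminal alkene carbon (SN2'), E2 loss of the mesylate to a conjugated diene, or base-induced fragmentation of the secondary peroxide once it has formed.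
- Fallback: the stereospecific displacement is replaced by an ionising perhydrolysis with separation of the C6' epimers, which the fixed C4' centre makes possible. It sets out from 16 and comes back at 18.
- An Appel reaction (CBr4, PPh3, CH2Cl2) gives {[(1E,3S,5S)-5-bromo-1-iodo-2,6-dimethylhepta-1,6-dien-3-yl]oxy}triethylsilane F5.
- Silver-assisted perhydrolysis (AgOTf, anhydrous H2O2 in Et2O, 2,6-di-tert-butylpyridine, −40 °C) and chromatography give {[(1E,3S,5S)-5-hydroperoxy-1-iodo-2,6-dimethylhepta-1,6-dien-3-yl]oxy}triethylsilane F6.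
- Ketalisation with 2-methoxypropene and catalytic PPTS gives 18.

3. Step 7.
- What may go wrong: weak enantioface discrimination by the unsubstituted enol borinate, and polymerisation of the vinyl ketone during enolisation.
- Fallback: the stoichiometric chiral boron enolate is replaced by a catalytic open-transition-state aldol. It sets out from 11 and 10 and comes back at 14.
- Compound 11 is converted with TMSOTf and Et3N into trimethyl[(3-methylbuta-1,3-dien-2-yl)oxy]silane F7.
- F7 is added to 10 in a Mukaiyama aldol reaction promoted by SiCl4 and a catalytic chiral bisphosphoramide, with the antipode chosen for si-face addition (CH2Cl2, −78 °C). Aqueous work-up gives 14.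

Further compounds
F1 | step 11 | tert-butyl [(5-methyl-2-oxo-2H-chromen-4-yl)oxy]acetate | CC(C)(C)OC(=O)COc1cc(=O)oc2cccc(C)c12
F2 | step 11 | [(5-methyl-2-oxo-2H-chromen-4-yl)oxy]acetic acid | OC(=O)COc1cc(=O)oc2cccc(C)c12
F3 | step 11 | 4-{[(2E,4S,6R)-6-hydroxy-3,7-dimethyl-4-(triethylsilyloxy)octa-2,7-dien-1-yl]oxy}-5-methyl-2H-chromen-2-one | C=C(C)[C@@H](C[C@H](O[Si](CC)(CC)CC)/C(C)=C/COc1cc(=O)oc2cccc(C)c12)O
F4 | step 11 | (3R,5S,6E)-2,6-dimethyl-8-[(5-methyl-2-oxo-2H-chromen-4-yl)oxy]-5-(triethylsilyloxy)octa-1,6-dien-3-yl methanesulfonate | C=C(C)[C@@H](C[C@H](O[Si](CC)(CC)CC)/C(C)=C/COc1cc(=O)oc2cccc(C)c12)OS(C)(=O)=O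
F5 | step 10 | {[(1E,3S,5S)-5-bromo-1-iodo-2,6-dimethylhepta-1,6-dien-3-yl]oxy}triethylsilane | C=C(C)[C@H](C[C@H](O[Si](CC)(CC)CC)/C(C)=C/I)Br
F6 | step 10 | {[(1E,3S,5S)-5-hydroperoxy-1-iodo-2,6-dimethylhepta-1,6-dien-3-yl]oxy}triethylsilane | C=C(C)[C@H](C[C@H](O[Si](CC)(CC)CC)/C(C)=C/I)OO
F7 | step 7 | trimethyl[(3-methylbuta-1,3-dien-2-yl)oxy]silane | C=C(C)C(=C)O[Si](C)(C)C
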